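**Retrosynthetic overview**
1. Target ⇐ acid deprotection; the formyl group comes from ortho-lithiation/DMF, and the CH2OH from Ir C–H borylation, one-carbon homologation and oxidation, all on a symmetric 2,6-bis(MOM)benzyl decalin.
2. Benzyl decalin ⇐ 2-lithio-1,3-bis(methoxymethoxy)benzene (from resorcinol) + an α-quaternary β,γ-unsaturated aldehyde, with the benzylic oxygen removed by Li/NH3 in the same flask.
3. Quaternary aldehyde ⇐ Meinwald 1,2-methyl shift of a spiro vinyl oxirane (key step; the ring alkene is already in place) ⇐ sulfonium ethylide + bicyclic enone.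
4. Bicyclic enone ⇐ intramolecular aldol condensation ⇐ acetaldehyde Mukaiyama aldol ⇐ enantioselective Mukaiyama–Michael addition of an isobutyraldehyde enol silane to 6-methylcyclohex-2-enone.
5. Ring order: ring B is bought, ring A is closed in step 5, and the arene is attached whole and functionalised last.

Assumption: the target is made as the open hydroxy-aldehyde drawn; racemic 6-methylcyclohex-2-en-1-one is used because its methyl-bearing centre is equilibrated in step 5.

**Route**

Step 1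
Reactants: 1 isobutyraldehyde (2-methylpropanal)
Product: 2 2-methyl-1-(trimethylsilyloxy)prop-1-ene
Conditions: Me3SiCl, Et3N, DMF, 100 °C; distil
Reagents that add atoms: chlorotrimethylsilane, C[Si](C)(C)Cl
Why: Thermodynamic silyl enol ether formation (House conditions); the aldehyde has one enolisable position, so a single enol silane forms.

Step 2
Reactants: 2 2-methyl-1-(trimethylsilyloxy)prop-1-ene; 3 rac-6-methylcyclohex-2-en-1-one
Product: 5 2-methyl-2-[(1R)-4-methyl-3-oxocyclohexyl]propanal (both ring C4 epimers), via ring trimethylsilyl enol ether 4 (not isolated)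
Conditions: (R)-1-(2-methylphenyl)-3,3-diphenyltetrahydro-1H,3H-pyrrolo[1,2-c][1,3,2]oxazaborole·HN(SO2CF3)2 (10 mol %), Ph3PO (15 mol %), toluene, −20 °C; then 1 M aq HCl, THF, 0 °C
Reagents that add atoms: none
Why: Proposed new method: an enantioselective Mukaiyama–Michael addition in which the oxazaborolidinium ion binds the enone carbonyl, its aryl wall covers the Si face of the β-carbon, and the enol silane attacks the Re face with silyl transfer to the enolate oxygen, which sets the ring stereocentre as R and forms the quaternary–tertiary C–C bond (the mirror-image catalyst is used if the facial sense proves reversed); the closest known reaction is the same catalyst's Michael addition of silyl ketene acetals (such as the methyl isobutyrate acetal) to cyclohexenone, extended here to a less nucleophilic aldehyde-derived enol silane, and the methyl-bearing centre stays a mixture until step 5.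

Step 3
Reactants: 6 tetrahydrofuran
Product: 8 triethyl(vinyloxy)silane, via lithium ethenolate 7 (not isolated)
Conditions: n-BuLi, THF (substrate and solvent), 25 °C, 16 h; then Et3SiCl, 0 °C
Reagents that add atoms: chlorotriethylsilane, CC[Si](Cl)(CC)CC
Why: α-Lithiated THF fragments to ethene and the lithium enolate of acetaldehyde, which is O-silylated (enolate trapping).

Step 4
Reactants: 5 2-methyl-2-[(1R)-4-methyl-3-oxocyclohexyl]propanal; 8 triethyl(vinyloxy)silane
Product: 9 (3R)-4-methyl-4-[(1R)-4-methyl-3-oxocyclohexyl]-3-(triethylsilyloxy)pentanal (both ring C4 epimers)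
Conditions: IDPi HN[P(=NSO2CF3)(O2C20H10Ar2)]2, Ar = 3,5-(CF3)2C6H3 on each BINOL unit (1 mol %, using the catalyst enantiomer that gives the (3R) product), 8 (1.5 equiv), toluene, −60 °C
Reagents that add atoms: none
Why: Catalyst-controlled Mukaiyama aldol (single aldolisation of an acetaldehyde enol silane by silylium–imidodiphosphorimidate ion pairing) in which the confined chiral anion directs the enol silane to the Re face of the neopentyl aldehyde, setting the carbinol centre as R and delivering it already silyl-protected, while the ketone is too unreactive to compete.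

Step 5
Reactants: 9 (3R)-4-methyl-4-[(1R)-4-methyl-3-oxocyclohexyl]-3-(triethylsilyloxy)pentanal
Product: 10 (2R,4aS,6R)-2,5,5-trimethyl-6-(triethylsilyloxy)-3,4,4a,5,6,7-hexahydronaphthalen-1(2H)-one
Conditions: (PhCH2)2NH2+ CF3CO2− (0.3 equiv), toluene, 60 °C
Reagents that add atoms: none
Why: Intramolecular aldol condensation through the aldehyde iminium and the ketone enol, in which only the ring CH2 next to the carbonyl can reach the aldehyde through a six-membered transition state, dehydration gives the conjugated enone (ring A), and the α-methyl centre equilibrates to the equatorial (2R) epimer.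

Step 6
Reactants: 10 (2R,4aS,6R)-2,5,5-trimethyl-6-(triethylsilyloxy)-3,4,4a,5,6,7-hexahydronaphthalen-1(2H)-one
Product: 11 (1S,2R,3'R,4aS,6R)-2,3',5,5-tetramethyl-6-(triethylsilyloxy)-3,4,4a,5,6,7-hexahydro-2H-spiro[naphthalene-1,2'-oxirane]
Conditions: [Ph2S-CH2CH3]+ BF4−, LiN(i-Pr)2, DME, −78 °C; then 10, −78 → −30 °C
Reagents that add atoms: ethyldiphenylsulfonium tetrafluoroborate, CC[S+](c1ccccc1)c1ccccc1.F[B-](F)(F)F
Why: Corey–Chaykovsky epoxidation, in which the unstabilised sulfonium ylide adds 1,2 to the enone from the axial face anti to the axial hydrogen at C2, so the new C–C bond is axial and the oxirane oxygen equatorial, with the ylide methyl turned away from the C2 methyl group.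

Step 7
Reactants: 11 (1S,2R,3'R,4aS,6R)-2,3',5,5-tetramethyl-6-(triethylsilyloxy)-3,4,4a,5,6,7-hexahydro-2H-spiro[naphthalene-1,2'-oxirane]
Product: 12 (1S,2R,4aR,6R)-1,2,5,5-tetramethyl-6-(triethylsilyloxy)-1,2,3,4,4a,5,6,7-octahydronaphthalene-1-carbaldehyde
Conditions: MeAl(OAr)2, Ar = 4-bromo-2,6-di-tert-butylphenyl (MABR, 20 mol %), CH2Cl2, −78 → −20 °C
Reagents that add atoms: none
Why: Meinwald rearrangement (semipinacol-type 1,2-shift) in which the bulky aluminium Lewis acid ionises the allylic tertiary C–O bond and the oxirane methyl migrates to C1 on the axial face anti to the departing oxygen while the aluminate rotates away from the C2 methyl, so the former oxirane carbon becomes the equatorial formyl group and C1 becomes the (S)-quaternary centre cis to the C2 methyl; that rotamer disfavours the competing hydride shift.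

Step 8
Reactants: 13 resorcinol (benzene-1,3-diol)
Product: 14 1,3-bis(methoxymethoxy)benzene
Conditions: MeOCH2Cl, i-Pr2NEt, CH2Cl2, 0 °C → rt
Reagents that add atoms: chloromethyl methyl ether, COCCl
Why: O-Alkylation of both phenols (Williamson-type acetal formation) installs the groups that later direct both lithiations.

Step 9
Reactants: 12 (1S,2R,4aR,6R)-1,2,5,5-tetramethyl-6-(triethylsilyloxy)-1,2,3,4,4a,5,6,7-octahydronaphthalene-1-carbaldehyde; 14 1,3-bis(methoxymethoxy)benzene
Product: 17 (1S,2R,4aR,6R)-1-[2,6-bis(methoxymethoxy)benzyl]-1,2,5,5-tetramethyl-6-(triethylsilyloxy)-1,2,3,4,4a,5,6,7-octahydronaphthalene, via aryllithium 15 (not isolated), via lithium benzylic alkoxide 16 (not isolated)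
Conditions: 14, n-BuLi, THF, 0 °C; 12, −78 → 0 °C; then NH3(l), Li, −78 °C; NH4Cl
Reagents that add atoms: none
Why: Directed ortho-metalation between the two MOM ethers, 1,2-addition of the aryllithium to the non-enolisable aldehyde, and dissolving-metal hydrogenolysis of the benzylic C–O bond in the same flask (tandem addition–reduction), with no stereocentre touched.

Step 10
Reactants: 17 (1S,2R,4aR,6R)-1-[2,6-bis(methoxymethoxy)benzyl]-1,2,5,5-tetramethyl-6-(triethylsilyloxy)-1,2,3,4,4a,5,6,7-octahydronaphthalene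
Product: 18 2-[3,5-bis(methoxymethoxy)-4-{[(1S,2R,4aR,6R)-1,2,5,5-tetramethyl-6-(triethylsilyloxy)-1,2,3,4,4a,5,6,7-octahydronaphthalen-1-yl]methyl}phenyl]-4,4,5,5-tetramethyl-1,3,2-dioxaborolane
Conditions: [Ir(OMe)(cod)]2 (1.5 mol %), 4,4'-di-tert-butyl-2,2'-bipyridine (3 mol %), B2pin2 (1.0 equiv), THF, 70 °C
Reagents that add atoms: bis(pinacolato)diboron, CC1(C)OB(OC1(C)C)B1OC(C)(C)C(C)(C)O1
Why: Sterically controlled iridium-catalysed aromatic C–H borylation, which takes the only aryl C–H without an ortho substituent (para to the benzylic carbon).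

Step 11
Reactants: 18 2-[3,5-bis(methoxymethoxy)-4-{[(1S,2R,4aR,6R)-1,2,5,5-tetramethyl-6-(triethylsilyloxy)-1,2,3,4,4a,5,6,7-octahydronaphthalen-1-yl]methyl}phenyl]-4,4,5,5-tetramethyl-1,3,2-dioxaborolane
Product: 20 [3,5-bis(methoxymethoxy)-4-{[(1S,2R,4aR,6R)-1,2,5,5-tetramethyl-6-(triethylsilyloxy)-1,2,3,4,4a,5,6,7-octahydronaphthalen-1-yl]methyl}phenyl]methanol, via benzylic pinacol boronate 19 (not isolated)
Conditions: BrCH2Cl, n-BuLi, THF, −78 °C → rt; then NaOH, H2O2, 0 °C
Reagents that add atoms: bromochloromethane, ClCBr; hydrogen peroxide, OO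
Why: Matteson homologation (aryl 1,2-metallate shift onto the chloromethyl carbon) followed by oxidation of the benzylic C–B bond.

Step 12
Reactants: 20 [3,5-bis(methoxymethoxy)-4-{[(1S,2R,4aR,6R)-1,2,5,5-tetramethyl-6-(triethylsilyloxy)-1,2,3,4,4a,5,6,7-octahydronaphthalen-1-yl]methyl}phenyl]methanol
Product: 22 6-(hydroxymethyl)-2,4-bis(methoxymethoxy)-3-{[(1S,2R,4aR,6R)-1,2,5,5-tetramethyl-6-(triethylsilyloxy)-1,2,3,4,4a,5,6,7-octahydronaphthalen-1-yl]methyl}benzaldehyde, via dilithiated benzyl alkoxide 21 (not isolated)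
Conditions: n-BuLi (2.5 equiv), Me2NCH2CH2NMe2, THF, −20 → 0 °C; DMF, −78 °C → rt; H2O
Reagents that add atoms: N,N-dimethylformamide, CN(C)C=O
Why: Directed ortho-metalation at the ring position flanked by a MOM ether and the lithium benzyloxide, then formylation with DMF; the two candidate positions are equivalent, so one product forms.

Step 13
Reactants: 22 6-(hydroxymethyl)-2,4-bis(methoxymethoxy)-3-{[(1S,2R,4aR,6R)-1,2,5,5-tetramethyl-6-(triethylsilyloxy)-1,2,3,4,4a,5,6,7-octahydronaphthalen-1-yl]methyl}benzaldehyde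
Product: 23 2,4-dihydroxy-6-(hydroxymethyl)-3-{[(1S,2R,4aR,6R)-6-hydroxy-1,2,5,5-tetramethyl-1,2,3,4,4a,5,6,7-octahydronaphthalen-1-yl]methyl}benzaldehyde (target)
Conditions: 3 M aq HCl, THF, 40 °C
Reagents that add atoms: none
Why: Acid hydrolysis of the two aryl MOM acetals and the triethylsilyl ether; dilute aqueous acid should leave the hindered trisubstituted alkene alone, and the aqueous medium keeps the hydroxy-aldehyde from forming a methyl acetal.

**Compound list**
1 | isobutyraldehyde | CC(C)C=O | starting material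
2 | 2-methyl-1-(trimethylsilyloxy)prop-1-ene | CC(C)=CO[Si](C)(C)C | intermediate
3 | rac-6-methylcyclohex-2-en-1-one | CC1CCC=CC1=O | starting material
4 | 2-methyl-2-[(1R)-4-methyl-3-(trimethylsilyloxy)cyclohex-2-en-1-yl]propanal (both C4 epimers) | CC1CC[C@@H](C(C)(C)C=O)C=C1O[Si](C)(C)C | intermediate
5 | 2-methyl-2-[(1R)-4-methyl-3-oxocyclohexyl]propanal (both C4 epimers) | CC1CC[C@@H](C(C)(C)C=O)CC1=O | intermediate
6 | tetrahydrofuran | C1CCOC1 | starting material
7 | lithium ethenolate | [Li+].[O-]C=C | intermediate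
8 | triethyl(vinyloxy)silane | C=CO[Si](CC)(CC)CC | intermediate
9 | (3R)-4-methyl-4-[(1R)-4-methyl-3-oxocyclohexyl]-3-(triethylsilyloxy)pentanal (both ring C4 epimers) | CC1CC[C@@H](C(C)(C)[C@H](O[Si](CC)(CC)CC)CC=O)CC1=O | intermediate
10 | (2R,4aS,6R)-2,5,5-trimethyl-6-(triethylsilyloxy)-3,4,4a,5,6,7-hexahydronaphthalen-1(2H)-one | C[C@@H]1CC[C@@H]2C(=CC[C@@H](O[Si](CC)(CC)CC)C2(C)C)C1=O | intermediate
11 | (1S,2R,3'R,4aS,6R)-2,3',5,5-tetramethyl-6-(triethylsilyloxy)-3,4,4a,5,6,7-hexahydro-2H-spiro[naphthalene-1,2'-oxirane] | C[C@@H]1CC[C@@H]2C(=CC[C@@H](O[Si](CC)(CC)CC)C2(C)C)[C@@]13O[C@@H]3C | intermediate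
12 | (1S,2R,4aR,6R)-1,2,5,5-tetramethyl-6-(triethylsilyloxy)-1,2,3,4,4a,5,6,7-octahydronaphthalene-1-carbaldehyde | C[C@@H]1CC[C@@H]2C(=CC[C@@H](O[Si](CC)(CC)CC)C2(C)C)[C@@]1(C)C=O | intermediate
13 | resorcinol | Oc1cccc(O)c1 | starting material
14 | 1,3-bis(methoxymethoxy)benzene | COCOc1cccc(OCOC)c1 | intermediate
15 | [2,6-bis(methoxymethoxy)phenyl]lithium | [Li]c1c(OCOC)cccc1OCOC | intermediate
16 | lithium [2,6-bis(methoxymethoxy)phenyl][(1S,2R,4aR,6R)-1,2,5,5-tetramethyl-6-(triethylsilyloxy)-1,2,3,4,4a,5,6,7-octahydronaphthalen-1-yl]methanolate (both carbinol epimers) | C[C@@H]1CC[C@@H]2C(=CC[C@@H](O[Si](CC)(CC)CC)C2(C)C)[C@@]1(C)C(O[Li])c1c(OCOC)cccc1OCOC | intermediate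
17 | (1S,2R,4aR,6R)-1-[2,6-bis(methoxymethoxy)benzyl]-1,2,5,5-tetramethyl-6-(triethylsilyloxy)-1,2,3,4,4a,5,6,7-octahydronaphthalene | C[C@@H]1CC[C@@H]2C(=CC[C@@H](O[Si](CC)(CC)CC)C2(C)C)[C@@]1(C)Cc1c(OCOC)cccc1OCOC | intermediate
18 | 2-[3,5-bis(methoxymethoxy)-4-{[(1S,2R,4aR,6R)-1,2,5,5-tetramethyl-6-(triethylsilyloxy)-1,2,3,4,4a,5,6,7-octahydronaphthalen-1-yl]methyl}phenyl]-4,4,5,5-tetramethyl-1,3,2-dioxaborolane | C[C@@H]1CC[C@@H]2C(=CC[C@@H](O[Si](CC)(CC)CC)C2(C)C)[C@@]1(C)Cc1c(OCOC)cc(B3OC(C)(C)C(C)(C)O3)cc1OCOC | intermediate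
19 | 2-[3,5-bis(methoxymethoxy)-4-{[(1S,2R,4aR,6R)-1,2,5,5-tetramethyl-6-(triethylsilyloxy)-1,2,3,4,4a,5,6,7-octahydronaphthalen-1-yl]methyl}benzyl]-4,4,5,5-tetramethyl-1,3,2-dioxaborolane | C[C@@H]1CC[C@@H]2C(=CC[C@@H](O[Si](CC)(CC)CC)C2(C)C)[C@@]1(C)Cc1c(OCOC)cc(CB3OC(C)(C)C(C)(C)O3)cc1OCOC | intermediate
20 | [3,5-bis(methoxymethoxy)-4-{[(1S,2R,4aR,6R)-1,2,5,5-tetramethyl-6-(triethylsilyloxy)-1,2,3,4,4a,5,6,7-octahydronaphthalen-1-yl]methyl}phenyl]methanol | C[C@@H]1CC[C@@H]2C(=CC[C@@H](O[Si](CC)(CC)CC)C2(C)C)[C@@]1(C)Cc1c(OCOC)cc(CO)cc1OCOC | intermediate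
21 | O,2-dilithio derivative of 20 (lithium benzyloxide lithiated at the ring carbon between CH2OLi and OMOM) | C[C@@H]1CC[C@@H]2C(=CC[C@@H](O[Si](CC)(CC)CC)C2(C)C)[C@@]1(C)Cc1c(OCOC)cc(CO[Li])c([Li])c1OCOC | intermediate
22 | 6-(hydroxymethyl)-2,4-bis(methoxymethoxy)-3-{[(1S,2R,4aR,6R)-1,2,5,5-tetramethyl-6-(triethylsilyloxy)-1,2,3,4,4a,5,6,7-octahydronaphthalen-1-yl]methyl}benzaldehyde | C[C@@H]1CC[C@@H]2C(=CC[C@@H](O[Si](CC)(CC)CC)C2(C)C)[C@@]1(C)Cc1c(OCOC)cc(CO)c(C=O)c1OCOC | intermediate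
23 | 2,4-dihydroxy-6-(hydroxymethyl)-3-{[(1S,2R,4aR,6R)-6-hydroxy-1,2,5,5-tetramethyl-1,2,3,4,4a,5,6,7-octahydronaphthalen-1-yl]methyl}benzaldehyde | C[C@@H]1CC[C@@H]2C(=CC[C@@H](O)C2(C)C)[C@@]1(C)Cc1c(O)cc(CO)c(C=O)c1O | target

**Totals**
Total steps: 13 (steps 1, 3 and 8 are short reagent or protecting-group preparations).
Longest linear sequence: 11 steps (1, 2, 4, 5, 6, 7, 9, 10, 11, 12, 13).

**Three steps most likely to fail**

Step 2 (the proposed new method). The aldehyde-derived enol silane may be too weak a nucleophile for the catalyst, or the facial control may erode. The fallback uses known chemistry, sets out from 3 and comes back at 5. Methyl isobutyrate is silylated (LiN(i-Pr)2, Me3SiCl, THF, −78 °C) to 1-methoxy-2-methyl-1-(trimethylsilyloxy)prop-1-ene F1. F1 adds to 3 under the same oxazaborolidinium triflimide, which is the established ketene-acetal Mukaiyama–Michael reaction, giving methyl 2-methyl-2-[(1R)-4-methyl-3-(trimethylsilyloxy)cyclohex-2-en-1-yl]propanoate F2. Acidic work-up hydrolyses it to methyl 2-methyl-2-[(1R)-4-methyl-3-oxocyclohexyl]propanoate F3. LiAlH4 (THF, 0 °C) reduces ester and ketone to 2-[(1R)-3-hydroxy-4-methylcyclohexyl]-2-methylpropan-1-ol F4, and Swern oxidation ((COCl)2, DMSO, Et3N) returns 5.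

Step 5. The β-silyloxy aldehyde may lose silanol to an enal, or the aldehyde enamine may attack the ketone, before the desired closure. The fallback closes ring A by metathesis instead; it sets out from 9 and comes back at 10. Ph3P=CH2 (1.05 equiv, THF, −78 °C) olefinates only the aldehyde to give (5R)-2-methyl-5-[(3R)-2-methyl-3-(triethylsilyloxy)hex-5-en-2-yl]cyclohexan-1-one F5. LiN(i-Pr)2 then [CH2=NMe2]+ I− at the less substituted α-carbon gives (5R)-6-[(dimethylamino)methyl]-2-methyl-5-[(3R)-2-methyl-3-(triethylsilyloxy)hex-5-en-2-yl]cyclohexan-1-one F6. MeI then NaHCO3 gives (5S)-2-methyl-6-methylidene-5-[(3R)-2-methyl-3-(triethylsilyloxy)hex-5-en-2-yl]cyclohexan-1-one F7. Ring-closing metathesis with the second-generation Hoveyda–Grubbs catalyst RuCl2(H2IMes)(=CH-C6H4-2-O-i-Pr) (toluene, 80 °C) gives 10, whose methyl-bearing centre is then equilibrated with (PhCH2)2NH2+ CF3CO2−.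

Step 7. Hydride may migrate instead of methyl (giving a methyl ketone), or the minor oxirane epimer from step 6 may lead to the wrong quaternary configuration.

**Further compounds**
F1 | step 2 | 1-methoxy-2-methyl-1-(trimethylsilyloxy)prop-1-ene | COC(O[Si](C)(C)C)=C(C)C
F2 | step 2 | methyl 2-methyl-2-[(1R)-4-methyl-3-(trimethylsilyloxy)cyclohex-2-en-1-yl]propanoate | CC1CC[C@@H](C(C)(C)C(=O)OC)C=C1O[Si](C)(C)C
F3 | step 2 | methyl 2-methyl-2-[(1R)-4-methyl-3-oxocyclohexyl]propanoate | CC1CC[C@@H](C(C)(C)C(=O)OC)CC1=O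
F4 | step 2 | 2-[(1R)-3-hydroxy-4-methylcyclohexyl]-2-methylpropan-1-ol | CC1CC[C@@H](C(C)(C)CO)CC1O
F5 | step 5 | (5R)-2-methyl-5-[(3R)-2-methyl-3-(triethylsilyloxy)hex-5-en-2-yl]cyclohexan-1-one | CC1CC[C@@H](C(C)(C)[C@H](O[Si](CC)(CC)CC)CC=C)CC1=O
F6 | step 5 | (5R)-6-[(dimethylamino)methyl]-2-methyl-5-[(3R)-2-methyl-3-(triethylsilyloxy)hex-5-en-2-yl]cyclohexan-1-one | CC1CC[C@@H](C(C)(C)[C@H](O[Si](CC)(CC)CC)CC=C)C(CN(C)C)C1=O
F7 | step 5 | (5S)-2-methyl-6-methylidene-5-[(3R)-2-methyl-3-(triethylsilyloxy)hex-5-en-2-yl]cyclohexan-1-one | CC1CC[C@@H](C(C)(C)[C@H](O[Si](CC)(CC)CC)CC=C)C(=C)C1=O
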